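A small charge of substrate, 43 mM, stands behind all four flasks, and the measure is the share of target in target plus side product, the selectivity.

| setting | red | grey | violet | green | noon | midnight | spring | dusk |
|---|---|---|---|---|---|---|---|---|
| substrate | 43 mM | 60 mM | 95 mM | 43 mM | 43 mM (fed, over 6.0 d) | 43 mM | 43 mM | 43 mM (fed, over 6.0 d) |
| partner A | 34.4 mM | 34.4 mM | 34.4 mM | 69 mM | 34.4 mM | 34.4 mM | 34.4 mM | 34.4 mM |
| partner B | 43 mM | 43 mM | 43 mM | 43 mM | 43.0 mM | 43.0 mM (fed, over 6.0 d) | 43.0 mM (fed, over 40 h) | 43.0 mM |
| temperature | 65 °C | 76 °C | 65 °C | 76 °C | 70 °C | 70 °C | 70 °C |  |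
| remark | run made earlier | run made earlier | run made earlier | run made earlier | all else is in the flask from the start; the feed brings no volume worth counting | all else is in the flask from the start; the feed brings no volume worth counting | all else is in the flask from the start; the feed brings no volume worth counting | the addition at 40 °C, then warmed to 70 °C; the feed brings no volume worth counting |
| time |  |  |  |  | 10 d | 10 d | 10 d | 10 d |

- red (time / d: target / %, side product / %): 0.500: 5.2, 0.9; 1.04: 13.1, 2.8; 2.50: 20.2, 6.6; 6.00: 22.7, 13.2
- grey (time / d: target / %, side product / %): 1.67: 14.8, 12.2; 3.00: 14.6, 18.5; 5.00: 15.6, 26.7; 6.00: 15.0, 29.4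
- violet (time / d: target / %, side product / %): 0.500: 2.7, 2.9; 1.04: 5.2, 6.2; 2.50: 6.0, 13.0; 6.00: 7.0, 25.3
- green (time / d: target / %, side product / %): 1.67: 23.2, 6.2; 3.00: 23.4, 9.7; 5.00: 22.9, 16.1; 6.00: 23.8, 17.7

(readings scatter by 0.5 percentage points)

1. which flask leads in share of target in target plus side product ("all alike" within 1.5 percentage points) (noon / midnight / spring / dusk / all alike)
2. share of target in target plus side product at the end, noon
3. share of target in target plus side product at the end, midnight
4. share of target in target plus side product at the end, spring
5. share of target in target plus side product at the end, dusk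

- in percentages every species weighs as the substrate in it: one side product counts as two
- a reading or a percentage of target counts all its forms, free or not

The earlier runs show two things. Target flattens: red holds 22.7 % at 6.00 d, and green, with 69 mM of partner A, holds 23.8 %. Side product keeps climbing meanwhile.

My colleague's forecast reads this as a matter of substrate level: “Feeding substrate keeps its level low, which starves the dimerisation”. It gives noon 75 %, midnight 50 %, spring 48 % and dusk 61 %, with noon leading.

I hold a different view. At 6.00 d, red has put just 35.9 % of its substrate into target and side product. So I expect fed substrate to pile up rather than stay low, and what counts is how long it stands hot.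

Let r be the late slope of side product, as a fraction of the charge per day at 43 mM. Red and green bracket 70 °C, and the mean of their slopes reads 0.0228 d⁻¹, the side clock. The slope rises with substrate, but less than in proportion: at 65 °C and equal partner A, violet's over red's reads 1.86, lower than their substrate ratio of 2.21.

Let H be the hot days, weighted by the fraction of substrate present. Noon's ramp gives 7.00 d, midnight and spring get 10 d, and dusk, counting its cold feed as nothing, gets 4.00 d. Side product is then r·H: 15.9 % for noon, 22.8 % for midnight and spring, and 9.10 % for dusk.

Taking red's stall as the target, my shares are 58.8 % for noon, 49.9 % for midnight and spring, and 71.4 % for dusk. So I put dusk first, where the forecast puts noon.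

The flasks give noon 49.5 %, midnight 56.1 %, spring 52.2 % and dusk 60.5 %. Dusk leads, and noon comes last. My dusk figure was too high; the forecast's 61 % was right within tolerance.

    substrate + partner B → open intermediate (k = 9.30 × 10⁻⁴ L mol⁻¹ s⁻¹, Ea = 77.0 kJ mol⁻¹)
    partner B + partner A → second intermediate (k = 5.80 × 10⁻⁴ L mol⁻¹ s⁻¹, Ea = 92.0 kJ mol⁻¹)
    open intermediate + second intermediate → target (k = 0.00140 L mol⁻¹ s⁻¹, Ea = 86.0 kJ mol⁻¹)
    2 second intermediate → homo product (k = 0.00200 L mol⁻¹ s⁻¹, Ea = 62.0 kJ mol⁻¹)
    substrate + open intermediate → side product (k = 2.80 × 10⁻⁵ L mol⁻¹ s⁻¹, Ea = 67.0 kJ mol⁻¹)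
    crystals ⇌ target, rate k6*(cs6 - [target]) while solid is left; crystals form when [target] > cs6 (solubility = 24.0 mM, k = 6.80 × 10⁻⁴ s⁻¹)
    (constants at 70 °C)

At 6.00 d, noon still held 67.5 % of its substrate. Its side product ended at 12.5 % against the clock's 15.9 %, and its target at 12.3 %, about half of red's stall. The neighbour is noon charged with 11 mM of substrate. Scaled to that charge, the clock gives 4.08 % of side product, and the flask holds 3.81 %. Here the forecast's picture fits: substrate ends at 19.9 %, and the share reaches 89.0 %, above the 75 % it forecast for noon.

Readings and results stem from a simulated flask for an exercise, and the scatter is random.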